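**Plan**

- Retrosynthesis: the C3a–C3 bond of the dihydrofuran ring is cut first, together with the C–O bond of the CH2OH arm on C3 (traced back to O2). The O1–C2 aryl ether bond is cut next, and last the two side-chain C=C bonds, which lead back to 5-iodovanillin and syringaldehyde.
- Forward: the ring C fragment (O-silyl sinapyl methyl carbonate) and the ring A fragment (methyl 5-iodoferulate) are made separately and joined at O1–C2 by iridium-catalysed allylic etherification. The dihydrofuran ring is closed last, then the ester is reduced and the silyl group removed.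
- Enabling feature: C3 carries a one-carbon CH2OH arm, so C3 plus that carbon can be read as a former vinyl group. With O1, C7a and C3a of ring A this gives a hex-5-enyl array (C3a–C7a–O1–C2–C3=CH2). A C3a aryl radical therefore closes 5-exo on C3, and the radical left on the arm takes up O2.
- Stereochemistry: C2 (R) comes from the chiral iridium catalyst; C3 (S) is set from C2 by trans-selective radical ring closure.

Key step: step 7

Numbering used below: benzofuran numbering (O1, C2, C3, C3a, C4 to C7, C7a); ring A is the benzo ring, ring C the syringyl ring.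

Assumption: the ligand enantiomer is written as (Ra,Rc,Rc) on the understanding that it delivers the (R) ether; if the sense of induction proves opposite, the (Sa,Sc,Sc) ligand is used with no other change.

**Step 1**
Reactants: 1 syringaldehyde
Product: 2 3,5-dimethoxy-4-(triisopropylsilyloxy)benzaldehyde
Conditions: TIPSCl, imidazole, DMF, rt
Reagents that add atoms: triisopropylsilyl chloride, CC(C)[Si](Cl)(C(C)C)C(C)C
Why: Silylation of a phenol with a silyl chloride and imidazole should give a hindered aryl silyl ether that is stable to the hydride, phenoxide and radical steps that follow.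

**Step 2**
Reactants: 2 3,5-dimethoxy-4-(triisopropylsilyloxy)benzaldehyde
Product: 3 ethyl (E)-3-[3,5-dimethoxy-4-(triisopropylsilyloxy)phenyl]prop-2-enoate
Conditions: (EtO)2P(O)CH2CO2Et, NaH, THF, 0 °C to rt
Reagents that add atoms: triethyl phosphonoacetate, CCOC(=O)CP(=O)(OCC)OCC
Why: The Horner–Wadsworth–Emmons reaction of an aromatic aldehyde with a stabilised phosphonate anion should give the E cinnamate.

**Step 3**
Reactants: 3 ethyl (E)-3-[3,5-dimethoxy-4-(triisopropylsilyloxy)phenyl]prop-2-enoate
Product: 4 (E)-3-[3,5-dimethoxy-4-(triisopropylsilyloxy)phenyl]prop-2-en-1-ol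
Conditions: i-Bu2AlH (2.2 equiv), CH2Cl2, −78 to 0 °C; aqueous potassium sodium tartrate
Reagents that add atoms: none
Why: Reduction of an α,β-unsaturated ester with i-Bu2AlH goes 1,2 and should give the allylic alcohol with the E double bond unchanged.

**Step 4**
Reactants: 4 (E)-3-[3,5-dimethoxy-4-(triisopropylsilyloxy)phenyl]prop-2-en-1-ol
Product: 5 (E)-3-[3,5-dimethoxy-4-(triisopropylsilyloxy)phenyl]prop-2-en-1-yl methyl carbonate
Conditions: ClCO2Me, pyridine, DMAP (cat.), CH2Cl2, 0 °C
Reagents that add atoms: methyl chloroformate, COC(=O)Cl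
Why: Acylation of a primary allylic alcohol with a chloroformate should give the linear allylic carbonate needed as the electrophile for allylic substitution.

**Step 5**
Reactants: 6 5-iodovanillin (4-hydroxy-3-iodo-5-methoxybenzaldehyde)
Product: 7 methyl (E)-3-(4-hydroxy-3-iodo-5-methoxyphenyl)prop-2-enoate (methyl 5-iodoferulate)
Conditions: Ph3P=CHCO2Me (1.3 equiv), toluene, 90 °C
Reagents that add atoms: methyl (triphenylphosphoranylidene)acetate, COC(=O)C=P(c1ccccc1)(c1ccccc1)c1ccccc1
Why: The Wittig reaction of a stabilised ylide tolerates a free phenol and should give the E cinnamate, placing the future side chain on ring A before the fragments are joined.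

**Step 6**
Reactants: 5 (E)-3-[3,5-dimethoxy-4-(triisopropylsilyloxy)phenyl]prop-2-en-1-yl methyl carbonate; 7 methyl (E)-3-(4-hydroxy-3-iodo-5-methoxyphenyl)prop-2-enoate
Product: 9 methyl (E)-3-[4-{[(1R)-1-(3,5-dimethoxy-4-triisopropylsilyloxyphenyl)prop-2-en-1-yl]oxy}-3-iodo-5-methoxyphenyl]prop-2-enoate, via sodium aryloxide 8 (not isolated)
Conditions: 7 (1.5 equiv), NaH, THF, 0 °C; then 5, [Ir(cod)Cl]2 (2 mol %), (Ra,Rc,Rc)-O,O'-(1,1'-binaphthalene-2,2'-diyl) N,N-bis(1-phenylethyl)phosphoramidite (4 mol %, catalyst pre-activated with n-PrNH2), THF, 40 °C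
Reagents that add atoms: none
Why: Iridium-catalysed asymmetric allylic etherification of a linear cinnamyl-type carbonate with an alkali aryloxide attacks the aryl-substituted allyl terminus, so the branched ether should form with the new benzylic centre (the future C2) set as R by the chiral phosphoramidite on the metallacyclic iridium allyl complex, while the methyl ester of 8 is indifferent to the methyl carbonate leaving group.

**Step 7**
Reactants: 9 methyl (E)-3-[4-{[(1R)-1-(3,5-dimethoxy-4-triisopropylsilyloxyphenyl)prop-2-en-1-yl]oxy}-3-iodo-5-methoxyphenyl]prop-2-enoate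
Product: 11 methyl (E)-3-[(2R,3S)-2-(3,5-dimethoxy-4-triisopropylsilyloxyphenyl)-3-(hydroxymethyl)-7-methoxy-2,3-dihydro-1-benzofuran-5-yl]prop-2-enoate, via hydroperoxide 10 (not isolated)
Conditions: Bu3SnH (1.5 equiv, syringe pump), Et3B (0.2 equiv), stream of dry air, toluene, 0 °C; then PPh3 (1.5 equiv), rt
Reagents that add atoms: dioxygen, O=O
Why: The tributyltin radical (started by Et3B and O2) abstracts iodine from 9 to give the C3a aryl radical, which adds to the inner vinyl carbon (C3); the primary radical left on the exocyclic carbon is captured by O2 faster than by the low stationary concentration of Bu3SnH, the peroxyl radical takes hydrogen from Bu3SnH to give hydroperoxide 10 and carry the chain, and PPh3 then reduces 10 to alcohol 11. The closest known reaction type is the oxygenative radical cyclization of unsaturated halides with tin hydride under air, together with aryl radical cyclization and nitroxide trapping of 2-iodoaryl allyl ethers and amides. The dihydrofuran ring closes in the 5-exo-trig mode. C3 is set by the existing C2 centre: in the chair-like transition state the C2 aryl group lies pseudo-equatorial and the vinyl terminus turns away from it, so the CH2 arm should end trans to the aryl group (3S), while C2 itself is not touched. The step needs 5-exo over 6-endo closure, ring closure before the aryl radical is reduced or oxygenated, and no attack on the cinnamate; the first two are secured by the very fast closure of 2-(allyloxy)aryl radicals and the slow addition of Bu3SnH, the last by the low reactivity of a β-aryl acrylate toward alkyl and peroxyl radicals.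

**Step 8**
Reactants: 11 methyl (E)-3-[(2R,3S)-2-(3,5-dimethoxy-4-triisopropylsilyloxyphenyl)-3-(hydroxymethyl)-7-methoxy-2,3-dihydro-1-benzofuran-5-yl]prop-2-enoate
Product: 12 (E)-3-[(2R,3S)-2-(3,5-dimethoxy-4-triisopropylsilyloxyphenyl)-3-(hydroxymethyl)-7-methoxy-2,3-dihydro-1-benzofuran-5-yl]prop-2-en-1-ol
Conditions: i-Bu2AlH (4 equiv), CH2Cl2, −78 °C; aqueous potassium sodium tartrate
Reagents that add atoms: none
Why: 1,2-Reduction of the cinnamate ester with i-Bu2AlH should give the E allylic alcohol without touching the aryl silyl ether, the benzylic ether or either stereocentre.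

**Step 9**
Reactants: 12 (E)-3-[(2R,3S)-2-(3,5-dimethoxy-4-triisopropylsilyloxyphenyl)-3-(hydroxymethyl)-7-methoxy-2,3-dihydro-1-benzofuran-5-yl]prop-2-en-1-ol
Product: 13 4-[(2R,3S)-3-(hydroxymethyl)-5-[(E)-3-hydroxyprop-1-enyl]-7-methoxy-2,3-dihydro-1-benzofuran-2-yl]-2,6-dimethoxyphenol (target)
Conditions: Bu4NF (1.1 equiv), AcOH (1.1 equiv), THF, 0 °C
Reagents that add atoms: none
Why: Fluoride cleavage of an aryl silyl ether is fast at 0 °C, and the acetic acid buffer keeps the freed phenol protonated so that it should not open the benzylic C2–O1 bond.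

**Compound list**

1 | syringaldehyde (4-hydroxy-3,5-dimethoxybenzaldehyde) | COc1cc(C=O)cc(OC)c1O | starting material
2 | 3,5-dimethoxy-4-(triisopropylsilyloxy)benzaldehyde | COc1cc(C=O)cc(OC)c1O[Si](C(C)C)(C(C)C)C(C)C | intermediate
3 | ethyl (E)-3-[3,5-dimethoxy-4-(triisopropylsilyloxy)phenyl]prop-2-enoate | CCOC(=O)/C=C/c1cc(OC)c(O[Si](C(C)C)(C(C)C)C(C)C)c(OC)c1 | intermediate
4 | (E)-3-[3,5-dimethoxy-4-(triisopropylsilyloxy)phenyl]prop-2-en-1-ol | OC/C=C/c1cc(OC)c(O[Si](C(C)C)(C(C)C)C(C)C)c(OC)c1 | intermediate
5 | (E)-3-[3,5-dimethoxy-4-(triisopropylsilyloxy)phenyl]prop-2-en-1-yl methyl carbonate | COC(=O)OC/C=C/c1cc(OC)c(O[Si](C(C)C)(C(C)C)C(C)C)c(OC)c1 | intermediate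
6 | 5-iodovanillin (4-hydroxy-3-iodo-5-methoxybenzaldehyde) | COc1cc(C=O)cc(I)c1O | starting material
7 | methyl (E)-3-(4-hydroxy-3-iodo-5-methoxyphenyl)prop-2-enoate | COC(=O)/C=C/c1cc(I)c(O)c(OC)c1 | intermediate
8 | sodium aryloxide of 7, formed in the flask | COC(=O)/C=C/c1cc(I)c([O-])c(OC)c1.[Na+] | intermediate
9 | methyl (E)-3-[4-{[(1R)-1-(3,5-dimethoxy-4-triisopropylsilyloxyphenyl)prop-2-en-1-yl]oxy}-3-iodo-5-methoxyphenyl]prop-2-enoate | C=C[C@@H](Oc1c(I)cc(/C=C/C(=O)OC)cc1OC)c1cc(OC)c(O[Si](C(C)C)(C(C)C)C(C)C)c(OC)c1 | intermediate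
10 | methyl (E)-3-[(2R,3S)-2-(3,5-dimethoxy-4-triisopropylsilyloxyphenyl)-3-(hydroperoxymethyl)-7-methoxy-2,3-dihydro-1-benzofuran-5-yl]prop-2-enoate, formed in the flask | COc1cc([C@@H]2Oc3c(OC)cc(/C=C/C(=O)OC)cc3[C@H]2COO)cc(OC)c1O[Si](C(C)C)(C(C)C)C(C)C | intermediate
11 | methyl (E)-3-[(2R,3S)-2-(3,5-dimethoxy-4-triisopropylsilyloxyphenyl)-3-(hydroxymethyl)-7-methoxy-2,3-dihydro-1-benzofuran-5-yl]prop-2-enoate | COc1cc([C@@H]2Oc3c(OC)cc(/C=C/C(=O)OC)cc3[C@H]2CO)cc(OC)c1O[Si](C(C)C)(C(C)C)C(C)C | intermediate
12 | (E)-3-[(2R,3S)-2-(3,5-dimethoxy-4-triisopropylsilyloxyphenyl)-3-(hydroxymethyl)-7-methoxy-2,3-dihydro-1-benzofuran-5-yl]prop-2-en-1-ol | COc1cc([C@@H]2Oc3c(OC)cc(/C=C/CO)cc3[C@H]2CO)cc(OC)c1O[Si](C(C)C)(C(C)C)C(C)C | intermediate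
13 | 4-[(2R,3S)-3-(hydroxymethyl)-5-[(E)-3-hydroxyprop-1-enyl]-7-methoxy-2,3-dihydro-1-benzofuran-2-yl]-2,6-dimethoxyphenol | COc1cc([C@@H]2Oc3c(OC)cc(/C=C/CO)cc3[C@H]2CO)cc(OC)c1O | target

**Step count**

Total: 9 steps. Longest linear sequence: 8 steps (steps 1 to 4 and 6 to 9); step 5 makes the ring A fragment in one step from 6.

**Steps most likely to fail**

Step 7. The ring closure may show poor facial selectivity at C3 (the cis isomer would have to be removed by chromatography). The cyclized radical may also be reduced by the tin hydride before it meets oxygen, or the benzylic ether position may be oxidised under air. Fallback: setting out from 9, the oxygen is delivered by a persistent nitroxide in place of the chain oxygenation. Treatment with Bu3SnH and TEMPO in toluene at 60 °C should close the ring and trap the primary radical by radical–radical coupling, giving methyl (E)-3-[(2R,3S)-2-(3,5-dimethoxy-4-triisopropylsilyloxyphenyl)-7-methoxy-3-{[(2,2,6,6-tetramethylpiperidin-1-yl)oxy]methyl}-2,3-dihydro-1-benzofuran-5-yl]prop-2-enoate F1. Reduction of the N–O bond with Zn in AcOH, THF and water at 50 °C then returns to the route at 11.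

Step 6. The hindered, electron-poor aryloxide may attack slowly, and reversible ionization of the product on the metal may erode both the branched-to-linear selectivity and the enantiomeric purity. Fallback: setting out from 2, addition of vinylmagnesium bromide in THF at −78 °C gives racemic 1-[3,5-dimethoxy-4-(triisopropylsilyloxy)phenyl]prop-2-en-1-ol F2. Kinetic resolution with Candida antarctica lipase B and vinyl acetate is expected to acylate the R enantiomer to (1R)-1-[3,5-dimethoxy-4-(triisopropylsilyloxy)phenyl]prop-2-en-1-yl acetate F3 and leave (1S)-1-[3,5-dimethoxy-4-(triisopropylsilyloxy)phenyl]prop-2-en-1-ol F4. A Mitsunobu reaction of F4 with phenol 7 (PPh3, DIAD, toluene, −20 °C) with inversion returns to the route at 9.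

Step 5. Proton transfer from the acidic iodophenol to the ylide may stall the olefination. Fallback: setting out from 6, a Knoevenagel–Doebner condensation with malonic acid (pyridine, piperidine, 90 °C) with loss of carbon dioxide gives (E)-3-(4-hydroxy-3-iodo-5-methoxyphenyl)prop-2-enoic acid F5. Fischer esterification (MeOH, H2SO4 cat., reflux) returns to the route at 7.

**Further compounds**

F1 | step 7 | methyl (E)-3-[(2R,3S)-2-(3,5-dimethoxy-4-triisopropylsilyloxyphenyl)-7-methoxy-3-{[(2,2,6,6-tetramethylpiperidin-1-yl)oxy]methyl}-2,3-dihydro-1-benzofuran-5-yl]prop-2-enoate | COc1cc([C@@H]2Oc3c(OC)cc(/C=C/C(=O)OC)cc3[C@H]2CON4C(C)(C)CCCC4(C)C)cc(OC)c1O[Si](C(C)C)(C(C)C)C(C)C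
F2 | step 6 | racemic 1-[3,5-dimethoxy-4-(triisopropylsilyloxy)phenyl]prop-2-en-1-ol | C=CC(O)c1cc(OC)c(O[Si](C(C)C)(C(C)C)C(C)C)c(OC)c1
F3 | step 6 | (1R)-1-[3,5-dimethoxy-4-(triisopropylsilyloxy)phenyl]prop-2-en-1-yl acetate | C=C[C@@H](OC(C)=O)c1cc(OC)c(O[Si](C(C)C)(C(C)C)C(C)C)c(OC)c1
F4 | step 6 | (1S)-1-[3,5-dimethoxy-4-(triisopropylsilyloxy)phenyl]prop-2-en-1-ol | C=C[C@H](O)c1cc(OC)c(O[Si](C(C)C)(C(C)C)C(C)C)c(OC)c1
F5 | step 5 | (E)-3-(4-hydroxy-3-iodo-5-methoxyphenyl)prop-2-enoic acid | OC(=O)/C=C/c1cc(I)c(O)c(OC)c1
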